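**Retrosynthetic overview**
Ring C is closed last: the C2–O1 bond comes from opening of a (2R,3S)-chalcone epoxide by the O1 phenol with inversion at C2. The epoxide comes from a chalcone whose C4–C4a bond is made by O1-directed lithiation of ring A and acylation with a ring B cinnamoyl Weinreb amide.
Ring A is built first and de novo from a vinylketene (from an α'-diazo enone) and a siloxyalkyne, in a cascade that forms C4a–C5, C7–C8, C4a–C8a and C6–C7.
The strategy rests on the pattern of ring A: a resorcinol with prenyl groups at C8 (between O1 and the 7-OH) and at C6, hydrogen at C5 and C4a, and two oxygens with different fates. The cascade fixes every position by connectivity: alkyne prenyl to C8, alkyne oxygen to O1 (silylated), ketene oxygen to the free 7-OH, diazoketone prenyl to C6.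
The two components come from 4-methylpent-3-enoic acid (ester homologation to the ynol ether) and 4-methylpent-3-en-1-ol (oxidation/Wittig, then diazo transfer). Ring B is carried in intact from 4-hydroxybenzaldehyde.
Order of ring formation: ring A (step 5), ring B brought in preformed (step 10), ring C (step 12).

Key step: step 5

Assumption: flavonoid numbering (O1, C2, C3, C4, C4a, C5 to C8, C8a) is used for ring atoms; MOM = methoxymethyl, TIPS = triisopropylsilyl; the facial preference of poly-L-leucine known for simple chalcones is taken to hold for chalcone 23.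

**Step 1**
Reactants: 1 4-methylpent-3-enoic acid
Product: 2 ethyl 4-methylpent-3-enoate
Conditions: EtI, K2CO3, DMF, 25 °C
Reagents that add atoms: iodoethane, CCI
Why: Carboxylate O-alkylation (SN2) under mild carbonate base gives the ester without the strong acid that would lactonize this β,γ-unsaturated acid or move its alkene into conjugation.

**Step 2**
Reactants: 2 ethyl 4-methylpent-3-enoate
Product: 5 triisopropyl[(5-methylhex-4-en-1-yn-1-yl)oxy]silane, via dibromomethyl ketone 3 (not isolated), via lithium ynolate 4 (not isolated)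
Conditions: CH2Br2, lithium 2,2,6,6-tetramethylpiperidide, THF, −78 °C; add 2; n-BuLi (excess), −78 → 25 °C; then i-Pr3SiCl, −78 → 0 °C
Reagents that add atoms: dibromomethane, BrCBr (one carbon in 5, both bromines in 3); chlorotriisopropylsilane, CC(C)[Si](Cl)(C(C)C)C(C)C; n-butyllithium, [Li]CCCC (lithium of 4 only)
Why: Kowalski ester homologation, in which LiCHBr2 adds to the ester, the enolate of dibromo ketone 3 undergoes bromine–lithium exchange and 1,2-shift to ynolate 4, and the bulky silyl chloride traps 4 on oxygen as the isolable TIPS ynol ether.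

**Step 3**
Reactants: 6 4-methylpent-3-en-1-ol; 7 1-(triphenylphosphoranylidene)propan-2-one
Product: 9 (E)-7-methylocta-3,6-dien-2-one, via 4-methylpent-3-enal 8 (not isolated)
Conditions: IBX (2-iodoxybenzoic acid), 7 present from the start, DMSO, 25 °C
Reagents that add atoms: none
Why: One-pot IBX oxidation and Wittig olefination, in which the isomerization-prone β,γ-unsaturated aldehyde 8 is trapped as it forms by the neutral stabilized ylide, which gives the E-enone.

**Step 4**
Reactants: 9 (E)-7-methylocta-3,6-dien-2-one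
Product: 11 (E)-1-diazo-7-methylocta-3,6-dien-2-one, via trifluoroacetyl diketone 10 (not isolated)
Conditions: LiN(SiMe3)2, THF, −78 °C; CF3CO2CH2CF3; then MsN3, Et3N, H2O, MeCN, 25 °C
Reagents that add atoms: methanesulfonyl azide, CS(=O)(=O)N=[N+]=[N-]; 2,2,2-trifluoroethyl trifluoroacetate, O=C(OCC(F)(F)F)C(F)(F)F (its CF3CO group is carried by intermediate 10 only)
Why: Detrifluoroacetylative diazo transfer, in which kinetic α'-deprotonation of the methyl ketone at −78 °C and trifluoroacetylation activate the methyl carbon so that the sulfonyl azide delivers N2 with loss of the trifluoroacetyl group; this is the standard entry to α'-diazo enones, which cannot be made from enoyl chlorides and diazomethane.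

**Step 5**
Reactants: 11 (E)-1-diazo-7-methylocta-3,6-dien-2-one; 5 triisopropyl[(5-methylhex-4-en-1-yn-1-yl)oxy]silane
Product: 15 2,6-bis(3-methylbut-2-enyl)-3-(triisopropylsilyloxy)phenol, via vinylketene 12 (not isolated), via 4-vinylcyclobutenone 13 (not isolated), via dienylketene 14 (not isolated)
Conditions: hν (300 nm, quartz), 5 in slight excess, ClCH2CH2Cl, 25 °C; then 80 °C
Reagents that add atoms: none
Why: Irradiation expels N2 and the vinyl group migrates to the carbene carbon (Wolff rearrangement, forming C4a–C5) to give vinylketene 12, whose ketene C=C adds the siloxyalkyne in a [2+2] cycloaddition (forming C7–C8 and C4a–C8a) to give cyclobutenone 13. Warming drives the strain-releasing, reversible 4π-electrocyclic opening of 13 to dienylketene 14, and ring A is closed by 6π-electrocyclization of 14 (forming C6–C7) followed by tautomerization of the cyclohexadienone to the phenol. This is the photochemical form of the Danheiser benzannulation, a known reaction of α'-diazo enones with trialkylsilyl ynol ethers. No stereocenter remains in 15, since the one sp3 ring carbon of 13 is lost on aromatization. The step needs regiocontrol and chemoselectivity: the polarized ynol ether bonds through its nucleophilic, prenyl-bearing carbon to the ketene carbonyl carbon, so this prenyl ends at C8 between the two oxygens, the silyloxy carbon becomes C8a and the ketene oxygen becomes the free 7-OH; the unactivated trisubstituted prenyl alkenes are far poorer ketene partners than the electron-rich alkyne, and the E-alkene of 12 keeps its own prenyl group out of reach of the ketene.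

**Step 6**
Reactants: 15 2,6-bis(3-methylbut-2-enyl)-3-(triisopropylsilyloxy)phenol
Product: 16 2,4-bis(3-methylbut-2-enyl)benzene-1,3-diol
Conditions: TBAF, THF, 0 °C
Reagents that add atoms: none
Why: Fluoride-induced cleavage of the aryl silyl ether frees the O1 phenol without acid, which would cyclize the ortho-prenyl phenols to chromans.

**Step 7**
Reactants: 16 2,4-bis(3-methylbut-2-enyl)benzene-1,3-diol
Product: 17 1,3-bis(methoxymethoxy)-2,4-bis(3-methylbut-2-enyl)benzene
Conditions: NaH, MOMCl, DMF, 0 → 25 °C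
Reagents that add atoms: chloromethyl methyl ether, COCCl
Why: Williamson O-alkylation of both phenoxides completes the exchange of silicon for MOM on O1, which now can direct metalation to C4a, and gives base-stable acetals on both oxygens.

**Step 8**
Reactants: 18 4-hydroxybenzaldehyde
Product: 19 4-(methoxymethoxy)benzaldehyde
Conditions: MOMCl, K2CO3, acetone, 25 °C
Reagents that add atoms: chloromethyl methyl ether, COCCl
Why: Phenoxide O-alkylation protects the ring B phenol in a form stable to organolithium and to basic peroxide.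

**Step 9**
Reactants: 19 4-(methoxymethoxy)benzaldehyde; 20 diethyl {2-[methoxy(methyl)amino]-2-oxoethyl}phosphonate
Product: 21 (2E)-N-methoxy-3-[4-(methoxymethoxy)phenyl]-N-methylprop-2-enamide
Conditions: NaH, THF, 0 → 25 °C
Reagents that add atoms: none
Why: Horner–Wadsworth–Emmons olefination with the stabilized amide phosphonate gives the E-configured cinnamoyl Weinreb amide.

**Step 10**
Reactants: 17 1,3-bis(methoxymethoxy)-2,4-bis(3-methylbut-2-enyl)benzene; 21 (2E)-N-methoxy-3-[4-(methoxymethoxy)phenyl]-N-methylprop-2-enamide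
Product: 23 (2E)-1-[2,4-bis(methoxymethoxy)-3,5-bis(3-methylbut-2-enyl)phenyl]-3-[4-(methoxymethoxy)phenyl]prop-2-en-1-one, via aryllithium 22 (not isolated)
Conditions: n-BuLi, TMEDA, Et2O, 0 → 25 °C; then 21, THF, −78 → 0 °C
Reagents that add atoms: n-butyllithium, [Li]CCCC (its lithium is carried by intermediate 22 only)
Why: Directed ortho-metalation, in which the O1 acetal directs lithiation to C4a (the only ring C–H ortho to an acetal oxygen) and the aryllithium adds once to the Weinreb amide through a stable chelated tetrahedral adduct, forming the C4–C4a bond and releasing the chalcone on work-up.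

**Step 11**
Reactants: 23 (2E)-1-[2,4-bis(methoxymethoxy)-3,5-bis(3-methylbut-2-enyl)phenyl]-3-[4-(methoxymethoxy)phenyl]prop-2-en-1-one
Product: 24 [2,4-bis(methoxymethoxy)-3,5-bis(3-methylbut-2-enyl)phenyl]{(2R,3S)-3-[4-(methoxymethoxy)phenyl]oxiran-2-yl}methanone
Conditions: poly-L-leucine (immobilized), urea·H2O2, DBU, THF, 25 °C
Reagents that add atoms: hydrogen peroxide (as its urea adduct), OO
Why: Juliá–Colonna epoxidation, in which hydroperoxide adds in conjugate fashion inside the helical L-polypeptide, which for chalcones leads to the (2R,3S)-trans-epoxide; this sets both stereocenters (the future C3 directly, the future C2 as its invertible precursor), and the nucleophilic oxidant leaves the electron-rich prenyl alkenes untouched.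

**Step 12**
Reactants: 24 [2,4-bis(methoxymethoxy)-3,5-bis(3-methylbut-2-enyl)phenyl]{(2R,3S)-3-[4-(methoxymethoxy)phenyl]oxiran-2-yl}methanone
Product: 27 lespeflorin B2 [(2R,3R)-3,7-dihydroxy-2-(4-hydroxyphenyl)-6,8-bis(3-methylbut-2-enyl)-2,3-dihydro-4H-chromen-4-one], via 2'-hydroxy epoxy ketone 25 (not isolated), via bis-MOM dihydroflavonol 26 (not isolated)
Conditions: HCl (3 M aq.), MeOH–THF, 45 °C, short reaction time
Reagents that add atoms: none
Why: Acidic acetal methanolysis first frees the carbonyl-chelated O1 phenol, which opens the protonated epoxide at the benzylic carbon (6-endo, favoured by the p-oxygenated aryl group) with inversion to give C2 as R, while C3 keeps the R configuration of the epoxide carbon; the 2,3-trans isomer is also the thermodynamic one, and the two remaining acetals are cleaved in the same operation.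

**Compound list**
1 | 4-methylpent-3-enoic acid | CC(C)=CCC(=O)O | starting material
2 | ethyl 4-methylpent-3-enoate | CCOC(=O)CC=C(C)C | intermediate
3 | 1,1-dibromo-5-methylhex-4-en-2-one (present as its lithium enolate) | CC(C)=CCC(=O)C(Br)Br | intermediate
4 | lithium 5-methylhex-4-en-1-yn-1-olate | [Li+].[O-]C#CCC=C(C)C | intermediate
5 | triisopropyl[(5-methylhex-4-en-1-yn-1-yl)oxy]silane | CC(C)=CCC#CO[Si](C(C)C)(C(C)C)C(C)C | intermediate
6 | 4-methylpent-3-en-1-ol | CC(C)=CCCO | starting material
7 | 1-(triphenylphosphoranylidene)propan-2-one | CC(=O)C=P(c1ccccc1)(c1ccccc1)c1ccccc1 | starting material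
8 | 4-methylpent-3-enal | CC(C)=CCC=O | intermediate
9 | (E)-7-methylocta-3,6-dien-2-one | CC(=O)/C=C/CC=C(C)C | intermediate
10 | (5E)-1,1,1-trifluoro-9-methyldeca-5,8-diene-2,4-dione | CC(C)=CC/C=C/C(=O)CC(=O)C(F)(F)F | intermediate
11 | (E)-1-diazo-7-methylocta-3,6-dien-2-one | [N-]=[N+]=CC(=O)/C=C/CC=C(C)C | intermediate
12 | (3E)-7-methylocta-1,3,6-trien-1-one (vinylketene) | O=C=C/C=C/CC=C(C)C | intermediate
13 | 4-[(1E)-5-methylhexa-1,4-dienyl]-2-(3-methylbut-2-enyl)-3-(triisopropylsilyloxy)cyclobut-2-en-1-one (racemic) | CC(C)=CCC1=C(O[Si](C(C)C)(C(C)C)C(C)C)C(/C=C/CC=C(C)C)C1=O | intermediate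
14 | (3E,5E)-9-methyl-2-(3-methylbut-2-enyl)-3-(triisopropylsilyloxy)deca-1,3,5,8-tetraen-1-one (dienylketene) | O=C=C(CC=C(C)C)/C(O[Si](C(C)C)(C(C)C)C(C)C)=C\C=C\CC=C(C)C | intermediate
15 | 2,6-bis(3-methylbut-2-enyl)-3-(triisopropylsilyloxy)phenol | CC(C)=CCc1ccc(O[Si](C(C)C)(C(C)C)C(C)C)c(CC=C(C)C)c1O | intermediate
16 | 2,4-bis(3-methylbut-2-enyl)benzene-1,3-diol | CC(C)=CCc1ccc(O)c(CC=C(C)C)c1O | intermediate
17 | 1,3-bis(methoxymethoxy)-2,4-bis(3-methylbut-2-enyl)benzene | COCOc1ccc(CC=C(C)C)c(OCOC)c1CC=C(C)C | intermediate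
18 | 4-hydroxybenzaldehyde | O=Cc1ccc(O)cc1 | starting material
19 | 4-(methoxymethoxy)benzaldehyde | COCOc1ccc(C=O)cc1 | intermediate
20 | diethyl {2-[methoxy(methyl)amino]-2-oxoethyl}phosphonate | CCOP(=O)(CC(=O)N(C)OC)OCC | starting material
21 | (2E)-N-methoxy-3-[4-(methoxymethoxy)phenyl]-N-methylprop-2-enamide | CON(C)C(=O)/C=C/c1ccc(OCOC)cc1 | intermediate
22 | [2,4-bis(methoxymethoxy)-3,5-bis(3-methylbut-2-enyl)phenyl]lithium | [Li]c1cc(CC=C(C)C)c(OCOC)c(CC=C(C)C)c1OCOC | intermediate
23 | (2E)-1-[2,4-bis(methoxymethoxy)-3,5-bis(3-methylbut-2-enyl)phenyl]-3-[4-(methoxymethoxy)phenyl]prop-2-en-1-one | COCOc1ccc(/C=C/C(=O)c2cc(CC=C(C)C)c(OCOC)c(CC=C(C)C)c2OCOC)cc1 | intermediate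
24 | [2,4-bis(methoxymethoxy)-3,5-bis(3-methylbut-2-enyl)phenyl]{(2R,3S)-3-[4-(methoxymethoxy)phenyl]oxiran-2-yl}methanone | O=C(c1cc(CC=C(C)C)c(OCOC)c(CC=C(C)C)c1OCOC)[C@@H]1O[C@H]1c1ccc(OCOC)cc1 | intermediate
25 | [2-hydroxy-4-(methoxymethoxy)-3,5-bis(3-methylbut-2-enyl)phenyl]{(2R,3S)-3-[4-(methoxymethoxy)phenyl]oxiran-2-yl}methanone | O=C(c1cc(CC=C(C)C)c(OCOC)c(CC=C(C)C)c1O)[C@@H]1O[C@H]1c1ccc(OCOC)cc1 | intermediate
26 | (2R,3R)-3-hydroxy-7-(methoxymethoxy)-2-[4-(methoxymethoxy)phenyl]-6,8-bis(3-methylbut-2-enyl)-2,3-dihydro-4H-chromen-4-one | CC(C)=CCc1cc2c(c(CC=C(C)C)c1OCOC)O[C@H](c1ccc(OCOC)cc1)[C@@H](O)C2=O | intermediate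
27 | lespeflorin B2, (2R,3R)-3,7-dihydroxy-2-(4-hydroxyphenyl)-6,8-bis(3-methylbut-2-enyl)-2,3-dihydro-4H-chromen-4-one | CC(C)=CCc1cc2c(c(CC=C(C)C)c1O)O[C@H](c1ccc(O)cc1)[C@@H](O)C2=O | target

**Step count**
Total: 12 steps. Longest linear sequence: 8 steps (1, 2, 5, 6, 7, 10, 11, 12; the branch through steps 3 and 4 is equally long).

**Steps most likely to fail**

Step 5. The photochemical stage may lose the vinylketene before the alkyne captures it: E-to-Z photoisomerization of the enone followed by a 1,5-hydrogen shift from the doubly allylic CH2, or ketene dimerization and acylation of the product phenol. The fallback sets out from 5, removes the skipped diene from the ketene component and makes the ketene thermally. Compound 5 is heated with cyclobut-2-en-1-one (toluene, 80 °C), the thermal form of the same benzannulation, to give 2-(3-methylbut-2-enyl)-3-(triisopropylsilyloxy)phenol F1. Pd(PPh3)4 (zerovalent palladium) and tert-butyl 2-methylbut-3-en-2-yl carbonate in THF convert the phenol into its 1,1-dimethylallyl ether, triisopropyl[3-(2-methylbut-3-en-2-yloxy)-2-(3-methylbut-2-enyl)phenoxy]silane F2. Aromatic Claisen rearrangement (N,N-diethylaniline, 160 °C) into the only free ortho position installs the C6 prenyl group and comes back to the route at 15.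

Step 10. Deprotonation may go to the benzylic and allylic CH2 of the C8 prenyl group, which sits between two acetal oxygens, instead of to the ring C–H at C4a; conjugate addition to the enamide is a second possible leak. The fallback sets out from 16 and avoids strong base at the arene. Magnesium phenoxide ortho-formylation (MgCl2, Et3N, paraformaldehyde, MeCN, reflux) can only reach C4a, the one open position ortho to a hydroxyl, and gives 2,4-dihydroxy-3,5-bis(3-methylbut-2-enyl)benzaldehyde F3. NaH/MOMCl gives 2,4-bis(methoxymethoxy)-3,5-bis(3-methylbut-2-enyl)benzaldehyde F4. MeMgBr (THF, 0 °C) gives racemic 1-[2,4-bis(methoxymethoxy)-3,5-bis(3-methylbut-2-enyl)phenyl]ethanol F5, and Dess–Martin oxidation gives 1-[2,4-bis(methoxymethoxy)-3,5-bis(3-methylbut-2-enyl)phenyl]ethanone F6. Claisen–Schmidt condensation of the ketone with 19 (KOH, EtOH, 25 °C) comes back to the route at 23.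

Step 12. While the hindered 7-O acetal is slowly cleaved, the freed 7-hydroxyl may add under acid catalysis to a flanking prenyl alkene (chroman formation), and methanol may capture the epoxide without ring closure. The fallback sets out from 16 and keeps O7 silylated through the acid step. One equivalent of MOMCl with i-Pr2NEt (CH2Cl2, 0 °C) should react at the less hindered O1 hydroxyl to give 3-(methoxymethoxy)-2,6-bis(3-methylbut-2-enyl)phenol F7. i-Pr3SiOTf and 2,6-lutidine give triisopropyl[3-(methoxymethoxy)-2,6-bis(3-methylbut-2-enyl)phenoxy]silane F8. Lithiation and acylation with 21 as in step 10 give (2E)-1-[2-(methoxymethoxy)-3,5-bis(3-methylbut-2-enyl)-4-(triisopropylsilyloxy)phenyl]-3-[4-(methoxymethoxy)phenyl]prop-2-en-1-one F9. Epoxidation as in step 11 gives [2-(methoxymethoxy)-3,5-bis(3-methylbut-2-enyl)-4-(triisopropylsilyloxy)phenyl]{(2R,3S)-3-[4-(methoxymethoxy)phenyl]oxiran-2-yl}methanone F10. Brief HCl/MeOH removes only the two unhindered acetals and closes ring C while no free phenol neighbours a prenyl group, giving (2R,3R)-3-hydroxy-2-(4-hydroxyphenyl)-6,8-bis(3-methylbut-2-enyl)-7-(triisopropylsilyloxy)-2,3-dihydro-4H-chromen-4-one F11. TBAF buffered with AcOH (THF, 0 °C) then comes back to the route at 27.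

**Further compounds**
F1 | step 5 | 2-(3-methylbut-2-enyl)-3-(triisopropylsilyloxy)phenol | CC(C)=CCc1c(O)cccc1O[Si](C(C)C)(C(C)C)C(C)C
F2 | step 5 | triisopropyl[3-(2-methylbut-3-en-2-yloxy)-2-(3-methylbut-2-enyl)phenoxy]silane | C=CC(C)(C)Oc1cccc(O[Si](C(C)C)(C(C)C)C(C)C)c1CC=C(C)C
F3 | step 10 | 2,4-dihydroxy-3,5-bis(3-methylbut-2-enyl)benzaldehyde | O=Cc1cc(CC=C(C)C)c(O)c(CC=C(C)C)c1O
F4 | step 10 | 2,4-bis(methoxymethoxy)-3,5-bis(3-methylbut-2-enyl)benzaldehyde | COCOc1c(C=O)cc(CC=C(C)C)c(OCOC)c1CC=C(C)C
F5 | step 10 | 1-[2,4-bis(methoxymethoxy)-3,5-bis(3-methylbut-2-enyl)phenyl]ethanol (racemic) | CC(O)c1cc(CC=C(C)C)c(OCOC)c(CC=C(C)C)c1OCOC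
F6 | step 10 | 1-[2,4-bis(methoxymethoxy)-3,5-bis(3-methylbut-2-enyl)phenyl]ethanone | CC(=O)c1cc(CC=C(C)C)c(OCOC)c(CC=C(C)C)c1OCOC
F7 | step 12 | 3-(methoxymethoxy)-2,6-bis(3-methylbut-2-enyl)phenol | COCOc1ccc(CC=C(C)C)c(O)c1CC=C(C)C
F8 | step 12 | triisopropyl[3-(methoxymethoxy)-2,6-bis(3-methylbut-2-enyl)phenoxy]silane | COCOc1ccc(CC=C(C)C)c(O[Si](C(C)C)(C(C)C)C(C)C)c1CC=C(C)C
F9 | step 12 | (2E)-1-[2-(methoxymethoxy)-3,5-bis(3-methylbut-2-enyl)-4-(triisopropylsilyloxy)phenyl]-3-[4-(methoxymethoxy)phenyl]prop-2-en-1-one | COCOc1ccc(/C=C/C(=O)c2cc(CC=C(C)C)c(O[Si](C(C)C)(C(C)C)C(C)C)c(CC=C(C)C)c2OCOC)cc1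
F10 | step 12 | [2-(methoxymethoxy)-3,5-bis(3-methylbut-2-enyl)-4-(triisopropylsilyloxy)phenyl]{(2R,3S)-3-[4-(methoxymethoxy)phenyl]oxiran-2-yl}methanone | O=C(c1cc(CC=C(C)C)c(O[Si](C(C)C)(C(C)C)C(C)C)c(CC=C(C)C)c1OCOC)[C@@H]1O[C@H]1c1ccc(OCOC)cc1
F11 | step 12 | (2R,3R)-3-hydroxy-2-(4-hydroxyphenyl)-6,8-bis(3-methylbut-2-enyl)-7-(triisopropylsilyloxy)-2,3-dihydro-4H-chromen-4-one | CC(C)=CCc1cc2c(c(CC=C(C)C)c1O[Si](C(C)C)(C(C)C)C(C)C)O[C@H](c1ccc(O)cc1)[C@@H](O)C2=O
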